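**Retrosynthetic overview** (germacrane numbering C1–C15 throughout)
1. Target 19 ⇐ seco epoxy aldehyde–bromomethylbutenolide 16 by a new chromium-catalysed, ligand-controlled intramolecular allylation: forms C6–C7, sets C6 and C7, closes the ten-membered ring and unveils the α-methylene lactone.
2. 16 ⇐ butenolide 14 by ring-closing metathesis of the 2-(bromomethyl)acrylate 13 of the C8 alcohol 11; the C9 isobutyrate is already in place.
3. C8/C9 anti-diol unit ⇐ chiral-phosphoric-acid-catalysed anti-silyloxyallylboration of enal 5 with (E)-γ-silyloxyallylboronate 7.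
4. Enal 5 ⇐ geraniol 1 (supplies C1–C6, C9, C10, C14, C15) by Sharpless epoxidation (C4, C5), PMB protection and SeO2 allylic oxidation.
5. Ring order: epoxide (step 1) → butenolide (step 10) → ten-membered carbocycle (step 13).

Assumption: the sense of induction of (R)-TRIP in step 6 (Re face of the enal) and of the (S,S)-bis(oxazolinyl)carbazole–chromium catalyst in step 13 (Si face of the epoxy aldehyde) is taken from models for simpler aldehydes; if experiment shows the opposite sense, the enantiomeric catalyst is used.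

**Route**

Step 1
Reactants: 1 geraniol
Product: 2 (2S,3S)-2,3-epoxygeraniol
Conditions: Ti(OiPr)4 (5 mol %), L-(+)-diethyl tartrate (6 mol %), t-BuOOH, 4 Å MS, CH2Cl2, −20 °C
Reagents that add atoms: tert-butyl hydroperoxide, CC(C)(C)OO
Why: Sharpless asymmetric epoxidation; the titanium–L-tartrate complex epoxidises only the allylic-alcohol alkene and gives the (2S,3S)-epoxide (C4 and C5 of the target), leaving the remote trisubstituted alkene untouched.

Step 2
Reactants: 2 (2S,3S)-2,3-epoxygeraniol
Product: 3 PMB ether of 2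
Conditions: NaH, 4-methoxybenzyl chloride, n-Bu4NI (cat.), THF/DMF, 0 °C → rt
Reagents that add atoms: 4-methoxybenzyl chloride, COc1ccc(CCl)cc1
Why: Williamson etherification of the primary alkoxide is faster than Payne rearrangement and touches no stereocentre; the PMB group can later be removed under neutral oxidative conditions.

Step 3
Reactants: 3 PMB ether of 2
Product: 4 (E)-allylic alcohol (C9–OH)
Conditions: SeO2 (20 mol %), t-BuOOH (3 equiv), CH2Cl2, 0 °C → rt
Reagents that add atoms: tert-butyl hydroperoxide, CC(C)(C)OO (oxygen transferred through SeO2)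
Why: Selenium dioxide allylic oxidation (ene reaction, then [2,3]-sigmatropic shift) hydroxylates the (E)-methyl group of the terminal trisubstituted alkene with retention of E geometry; epoxide and PMB ether are inert.

Step 4
Reactants: 4 (E)-allylic alcohol
Product: 5 (E)-enal (C9 aldehyde)
Conditions: MnO2, CH2Cl2, rt
Reagents that add atoms: none
Why: MnO2 oxidises only the allylic alcohol and keeps the E geometry, under neutral conditions that spare the epoxide.

Step 5
Reactants: 6 (E)-3-(tert-butyldimethylsilyloxy)prop-1-enylboronic acid pinacol ester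
Product: 7 (E)-3-(tert-butyldimethylsilyloxy)allylboronic acid pinacol ester
Conditions: [Ir(cod)(PPh2Me)2]PF6 (3 mol %, activated with H2), THF, rt
Reagents that add atoms: none
Why: Iridium-hydride-catalysed alkene transposition moves the double bond into conjugation with oxygen and gives the (E)-γ-silyloxyallylboronate selectively.

Step 6
Reactants: 5 (E)-enal; 7 (E)-γ-silyloxyallylboronate
Product: 9 anti adduct with C9–OH and C8–OTBS (8R,9S), via pinacol borate ester 8 (not isolated)
Conditions: 7 (1.5 equiv), (R)-TRIP [(R)-3,3'-bis(2,4,6-triisopropylphenyl)-1,1'-binaphthyl-2,2'-diyl hydrogen phosphate] (5 mol %), 4 Å MS, toluene, −40 °C; then aq. NaHCO3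
Reagents that add atoms: none
Why: Brønsted-acid-catalysed allylboration through a closed chair transition state; the (E)-γ-silyloxy group sits equatorial, which gives the anti (erythro) C8/C9 relationship, and the chiral phosphoric acid directs allyl transfer to the Re face of the enal, setting 9S and hence 8R.

Step 7
Reactants: 9 anti adduct
Product: 10 C9 isobutyrate
Conditions: (i-PrCO)2O, DMAP (0.3 equiv), Et3N, CH2Cl2, 0 °C → rt
Reagents that add atoms: isobutyric anhydride, CC(C)C(=O)OC(=O)C(C)C
Why: DMAP-catalysed acylation of the only free hydroxyl installs the C9 ester of the target with retention.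

Step 8
Reactants: 10 C9 isobutyrate
Product: 11 C8 alcohol
Conditions: HF·pyridine, pyridine, THF, 0 °C → rt
Reagents that add atoms: none
Why: Buffered acidic fluoride cleaves the secondary TBS ether without 1,2-acyl migration (which basic fluoride would promote) and spares the epoxide, PMB ether and ester.

Step 9
Reactants: 11 C8 alcohol; 12 2-(bromomethyl)acrylic acid
Product: 13 C8 2-(bromomethyl)acrylate
Conditions: N,N'-diisopropylcarbodiimide, DMAP (5 mol %), CH2Cl2, 0 °C
Reagents that add atoms: none
Why: Steglich esterification of the allylic C8 alcohol brings in C11, C12 and C13 with the allylic bromide already in place; no stereocentre is touched.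

Step 10
Reactants: 13 C8 2-(bromomethyl)acrylate
Product: 14 3-(bromomethyl)butenolide
Conditions: second-generation Hoveyda–Grubbs catalyst RuCl2(=CH-C6H4-2-OiPr)(H2IMes) (10 mol %), toluene (5 mM), 80 °C
Reagents that add atoms: none
Why: Ring-closing metathesis between the terminal vinyl group and the acrylate forms the C7=C11 butenolide with loss of ethene; the trisubstituted C1=C10 alkene is too hindered to take part and C8 is unaffected.

Step 11
Reactants: 14 3-(bromomethyl)butenolide
Product: 15 epoxy alcohol (C6–OH)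
Conditions: DDQ, CH2Cl2/pH 7 buffer (10:1), 0 °C → rt
Reagents that add atoms: none
Why: Oxidative PMB cleavage is neutral and so tolerates the allylic bromide, the base-sensitive acyloxy butenolide and the epoxide.

Step 12
Reactants: 15 epoxy alcohol
Product: 16 epoxy aldehyde (seco precursor)
Conditions: Dess–Martin periodinane, NaHCO3, CH2Cl2, 0 °C → rt
Reagents that add atoms: none
Why: Buffered Dess–Martin oxidation gives the α,β-epoxy aldehyde without base, so the epoxide α-carbon (C5) and the bromomethylbutenolide are preserved.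

Step 13
Reactants: 16 epoxy aldehyde
Product: 19 (4S,5S,6S,7S,8R,9S)-4,5-epoxy-6-hydroxy-9-[(2-methylpropanoyl)oxy]germacra-1(10)E,11(13)-dien-12,8-olide (target), via allylchromium dichloride 17 (not isolated), via trimethylsilyl ether 18 (not isolated)
Conditions: CrCl2 (20 mol %), (S,S)-3,6-di-tert-butyl-1,8-bis(4-isopropyl-4,5-dihydrooxazol-2-yl)-9H-carbazole (22 mol %), i-Pr2NEt (40 mol %), Mn powder (3 equiv), Me3SiCl (2 equiv), THF, 16 added over 12 h to 2 mM, rt; then aq. citric acid/THF, 0 °C
Reagents that add atoms: chromium dichloride, Cl[Cr]Cl (chromium and chloride only in 17); chlorotrimethylsilane, C[Si](C)(C)Cl (silyl group only in 18)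
Why: Proposed new method: a ligand-controlled, chromium-catalysed Nozaki–Hiyama-type macro-allylation in which the butenolide is the allyl donor — divalent chromium (regenerated by Mn) reduces the allylic C–Br bond of 16 to the trivalent allylchromium 17, which adds through its γ-carbon C7 to the tethered aldehyde in a chair transition state; because the lactone ring locks C8 trans to the CH2–Cr arm, the chair gives the 6,7-relationship of the target, and the C2-symmetric bis(oxazolinyl)carbazole ligand, by selecting the Si face of the aldehyde, also fixes attack on the C7 face anti to the C8–C9 bond (trans-fused lactone, 6S,7S), in line with the Felkin–Anh preference of the epoxy aldehyde; Me3SiCl releases chromium from the alkoxide as silyl ether 18 (which blocks translactonisation) and mild acid then frees the C6 hydroxyl; the closest known reactions are the intermolecular chromium-catalysed enantioselective 2-(alkoxycarbonyl)allylation of aldehydes with acyclic bromomethyl acrylates, the zinc or indium Barbier reactions of 3-(bromomethyl)butenolides with aldehydes, and metal-mediated closures of ten-membered germacrane rings with acyclic allyl halides.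

**Compound list**
1 | geraniol, (2E)-3,7-dimethylocta-2,6-dien-1-ol | CC(C)=CCC/C(C)=C/CO | starting material
2 | [(2S,3S)-3-methyl-3-(4-methylpent-3-en-1-yl)oxiran-2-yl]methanol | OC[C@@H]1O[C@@]1(C)CCC=C(C)C | intermediate
3 | (2S,3S)-2-{[(4-methoxybenzyl)oxy]methyl}-3-methyl-3-(4-methylpent-3-en-1-yl)oxirane | COc1ccc(COC[C@@H]2O[C@@]2(C)CCC=C(C)C)cc1 | intermediate
4 | (2E)-5-[(2S,3S)-3-{[(4-methoxybenzyl)oxy]methyl}-2-methyloxiran-2-yl]-2-methylpent-2-en-1-ol | COc1ccc(COC[C@@H]2O[C@@]2(C)CC/C=C(\C)CO)cc1 | intermediate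
5 | (2E)-5-[(2S,3S)-3-{[(4-methoxybenzyl)oxy]methyl}-2-methyloxiran-2-yl]-2-methylpent-2-enal | COc1ccc(COC[C@@H]2O[C@@]2(C)CC/C=C(\C)C=O)cc1 | intermediate
6 | (E)-tert-butyldimethyl{[3-(4,4,5,5-tetramethyl-1,3,2-dioxaborolan-2-yl)prop-2-en-1-yl]oxy}silane | CC(C)(C)[Si](C)(C)OC/C=C/B1OC(C)(C)C(C)(C)O1 | starting material
7 | (E)-tert-butyldimethyl{[3-(4,4,5,5-tetramethyl-1,3,2-dioxaborolan-2-yl)prop-1-en-1-yl]oxy}silane | CC(C)(C)[Si](C)(C)O/C=C/CB1OC(C)(C)C(C)(C)O1 | intermediate
8 | pinacol borate ester of 9 (O–B(pin) on the C9 oxygen) | COc1ccc(COC[C@@H]2O[C@@]2(C)CC/C=C(\C)[C@H](OB3OC(C)(C)C(C)(C)O3)[C@H](O[Si](C)(C)C(C)(C)C)C=C)cc1 | intermediate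
9 | (3R,4S,5E)-3-[(tert-butyldimethylsilyl)oxy]-8-[(2S,3S)-3-{[(4-methoxybenzyl)oxy]methyl}-2-methyloxiran-2-yl]-5-methylocta-1,5-dien-4-ol | COc1ccc(COC[C@@H]2O[C@@]2(C)CC/C=C(\C)[C@H](O)[C@H](O[Si](C)(C)C(C)(C)C)C=C)cc1 | intermediate
10 | (3R,4S,5E)-3-[(tert-butyldimethylsilyl)oxy]-8-[(2S,3S)-3-{[(4-methoxybenzyl)oxy]methyl}-2-methyloxiran-2-yl]-5-methylocta-1,5-dien-4-yl 2-methylpropanoate | COc1ccc(COC[C@@H]2O[C@@]2(C)CC/C=C(\C)[C@H](OC(=O)C(C)C)[C@H](O[Si](C)(C)C(C)(C)C)C=C)cc1 | intermediate
11 | (3R,4S,5E)-3-hydroxy-8-[(2S,3S)-3-{[(4-methoxybenzyl)oxy]methyl}-2-methyloxiran-2-yl]-5-methylocta-1,5-dien-4-yl 2-methylpropanoate | COc1ccc(COC[C@@H]2O[C@@]2(C)CC/C=C(\C)[C@H](OC(=O)C(C)C)[C@H](O)C=C)cc1 | intermediate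
12 | 2-(bromomethyl)prop-2-enoic acid | C=C(CBr)C(=O)O | starting material
13 | (3R,4S,5E)-8-[(2S,3S)-3-{[(4-methoxybenzyl)oxy]methyl}-2-methyloxiran-2-yl]-5-methyl-4-[(2-methylpropanoyl)oxy]octa-1,5-dien-3-yl 2-(bromomethyl)prop-2-enoate | COc1ccc(COC[C@@H]2O[C@@]2(C)CC/C=C(\C)[C@H](OC(=O)C(C)C)[C@H](OC(=O)C(=C)CBr)C=C)cc1 | intermediate
14 | (1S,2E)-1-[(2R)-4-(bromomethyl)-5-oxo-2,5-dihydrofuran-2-yl]-5-[(2S,3S)-3-{[(4-methoxybenzyl)oxy]methyl}-2-methyloxiran-2-yl]-2-methylpent-2-en-1-yl 2-methylpropanoate | COc1ccc(COC[C@@H]2O[C@@]2(C)CC/C=C(\C)[C@H](OC(=O)C(C)C)[C@@H]3OC(=O)C(CBr)=C3)cc1 | intermediate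
15 | (1S,2E)-1-[(2R)-4-(bromomethyl)-5-oxo-2,5-dihydrofuran-2-yl]-5-[(2S,3S)-3-(hydroxymethyl)-2-methyloxiran-2-yl]-2-methylpent-2-en-1-yl 2-methylpropanoate | OC[C@@H]1O[C@@]1(C)CC/C=C(\C)[C@H](OC(=O)C(C)C)[C@@H]2OC(=O)C(CBr)=C2 | intermediate
16 | (1S,2E)-1-[(2R)-4-(bromomethyl)-5-oxo-2,5-dihydrofuran-2-yl]-5-[(2S,3R)-3-formyl-2-methyloxiran-2-yl]-2-methylpent-2-en-1-yl 2-methylpropanoate | O=C[C@@H]1O[C@@]1(C)CC/C=C(\C)[C@H](OC(=O)C(C)C)[C@@H]2OC(=O)C(CBr)=C2 | intermediate
17 | allylchromium dichloride from 16 (CH2–CrCl2 in place of CH2Br, trivalent chromium, chiral ligand not drawn) | O=C[C@@H]1O[C@@]1(C)CC/C=C(\C)[C@H](OC(=O)C(C)C)[C@@H]2OC(=O)C(C[Cr](Cl)Cl)=C2 | intermediate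
18 | 6-O-trimethylsilyl ether of 19 | C=C1C(=O)O[C@@H]2[C@@H]1[C@H](O[Si](C)(C)C)[C@@H]1O[C@@]1(C)CC/C=C(\C)[C@@H]2OC(=O)C(C)C | intermediate
19 | (4S,5S,6S,7S,8R,9S)-4,5-epoxy-6-hydroxy-9-[(2-methylpropanoyl)oxy]germacra-1(10)E,11(13)-dien-12,8-olide (CNP0220196.1) | C=C1C(=O)O[C@@H]2[C@@H]1[C@H](O)[C@@H]1O[C@@]1(C)CC/C=C(\C)[C@@H]2OC(=O)C(C)C | target

**Step count and risks**

Total step count: 13. Longest linear sequence: 12 steps (1 → 19 through steps 1–4 and 6–13; step 5 prepares reagent 7).

The three steps most likely to fail: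

Step 13 (the proposed new ring closure). The allylchromium may dimerise or be protonated before the ten-membered ring closes, or the ligand may not override the macrocyclic bias, giving the cis-fused lactone or the C6 epimer. The fallback sets out from 16 and comes back at 19, and replaces catalyst control by a substrate-controlled palladium/zinc umpolung. Pd(PPh3)4 (10 mol %) and Et2Zn (3 equiv) in THF at 2 mM (0 °C → rt) convert the allylic bromide, through a π-allylpalladium complex, into the allyl(ethyl)zinc species F4. F4 cyclises onto the epoxy aldehyde through the same chair transition state under Felkin and macrocyclic control, and aqueous NH4Cl work-up gives 19. Both elements are known chemistry: palladium-catalysed zinc umpolung allylation has closed epoxy-germacrane ten-membered rings at this bond, and bromomethylbutenolides are established Barbier donors.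

Step 6 (catalytic anti-silyloxyallylboration). The phosphoric acid may open the trisubstituted epoxide or cleave the silyl enol ether of 7, and the facial selectivity on this α-methyl enal is untested. The fallback sets out from 5 (with 7) and comes back at 9, and replaces catalyst control by kinetic resolution. Acid-free, uncatalysed allylboration (toluene, rt → 40 °C, then aq. NaHCO3) still gives only anti adducts, but as a roughly 1:1 mixture of 8 and the diastereomeric pinacol borate ester F1. Hydrolysis gives 9 and the (3S,4R)-alcohol F2. Sharpless kinetic resolution of the mixture [Ti(OiPr)4, L-(+)-diisopropyl tartrate, t-BuOOH (0.6 equiv), 4 Å MS, CH2Cl2, −20 °C] epoxidises the fast-reacting carbinol F2 to the epoxy alcohol F3, which is removed by chromatography, and leaves 9 (the slow-reacting 4S carbinol) unchanged.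

Step 3 (selenium dioxide oxidation). Low conversion, over-oxidation and selenium-mediated damage to the epoxide are possible. The fallback sets out from 3 and comes back at 5, bypassing 4, and replaces allylic oxidation by alkene metathesis. Cross-metathesis of the prenyl-type alkene of 3 with excess methacrolein, using second-generation Hoveyda–Grubbs catalyst RuCl2(=CH-C6H4-2-OiPr)(H2IMes) in CH2Cl2 at 40 °C, gives the (E)-enal 5 directly under thermodynamic control. New compounds on its way: none F0.

**Further compounds**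
F0 | step 3 | none | none
F1 | step 6 | pinacol borate ester of F2 | COc1ccc(COC[C@@H]2O[C@@]2(C)CC/C=C(\C)[C@@H](OB3OC(C)(C)C(C)(C)O3)[C@@H](O[Si](C)(C)C(C)(C)C)C=C)cc1
F2 | step 6 | (3S,4R,5E)-3-[(tert-butyldimethylsilyl)oxy]-8-[(2S,3S)-3-{[(4-methoxybenzyl)oxy]methyl}-2-methyloxiran-2-yl]-5-methylocta-1,5-dien-4-ol | COc1ccc(COC[C@@H]2O[C@@]2(C)CC/C=C(\C)[C@@H](O)[C@@H](O[Si](C)(C)C(C)(C)C)C=C)cc1
F3 | step 6 | (3S,4S,5S,6S)-3-[(tert-butyldimethylsilyl)oxy]-5,6-epoxy-8-[(2S,3S)-3-{[(4-methoxybenzyl)oxy]methyl}-2-methyloxiran-2-yl]-5-methyloct-1-en-4-ol | COc1ccc(COC[C@@H]2O[C@@]2(C)CC[C@@H]3O[C@@]3(C)[C@@H](O)[C@@H](O[Si](C)(C)C(C)(C)C)C=C)cc1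
F4 | step 13 | allyl(ethyl)zinc species from 16 (CH2–ZnEt in place of CH2Br) | O=C[C@@H]1O[C@@]1(C)CC/C=C(\C)[C@H](OC(=O)C(C)C)[C@@H]2OC(=O)C(C[Zn]CC)=C2
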